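**Retrosynthetic overview**
- The strategy rests on the acyclic succinate core: two adjacent methines, C2 (4-hydroxyphenyl, CO2Me) and C3 (arylmethyl, CO2H), whose two carboxyl carbons are different. The last disconnections are the aryl–prenyl bond (Suzuki–Miyaura on an aryl bromide) and the two aryl O–Si bonds.
- The free carboxyl at C3 is unmasked from an E-propenyl group (ozonolysis, then chlorite oxidation) after the other carboxyl has been methylated, so the half-ester regiochemistry is built in.
- The C2–C3 bond and both stereocentres come from one Ireland–Claisen rearrangement of an (R,Z)-allylic arylacetate.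
- That ester is assembled from 4-(triisopropylsilyloxy)phenylacetic acid and a Z-alkenol made from (R)-but-3-yn-2-ol by alkyne–benzyl coupling and semihydrogenation.
- No ring is formed at any stage; both benzene rings are bought.

Key step: step 8

Assumption: LiN(SiMe3)2/Me3SiCl is taken to convert the arylacetate ester into the silyl ketene acetal with the aryl group cis to the O-silyl oxygen, the usual outcome for arylacetates; the matched substrate for the opposite geometry is given under the fallbacks.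

Step 1
Reactants: 1 3-bromo-4-hydroxybenzaldehyde
Product: 2 3-bromo-4-(triisopropylsilyloxy)benzaldehyde
Conditions: TIPSCl (1.2 equiv), imidazole (2.5 equiv), DMF, rt
Reagents that add atoms: triisopropylsilyl chloride, CC(C)[Si](Cl)(C(C)C)C(C)C
Why: Imidazole-promoted O-silylation of the acidic ortho-bromophenol should be clean, and the bulky silyl ether is chosen because it should survive the Grignard, amide-base and aqueous phosphate steps and can be removed at the end by fluoride without acid.

Step 2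
Reactants: 2 3-bromo-4-(triisopropylsilyloxy)benzaldehyde
Product: 3 [3-bromo-4-(triisopropylsilyloxy)phenyl]methanol
Conditions: NaBH4, THF/MeOH, 0 °C
Reagents that add atoms: none
Why: Borohydride reduction of an aryl aldehyde is fast at 0 °C and should leave the aryl bromide and the aryl silyl ether untouched.

Step 3
Reactants: 3 [3-bromo-4-(triisopropylsilyloxy)phenyl]methanol
Product: 4 3-bromo-4-(triisopropylsilyloxy)benzyl bromide
Conditions: CBr4 (1.2 equiv), PPh3 (1.25 equiv), CH2Cl2, 0 °C
Reagents that add atoms: carbon tetrabromide, BrC(Br)(Br)Br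
Why: The Appel reaction converts the benzylic alcohol into the bromide under neutral conditions that the silyl ether tolerates.

Step 4
Reactants: 5 (R)-but-3-yn-2-ol; 4 3-bromo-4-(triisopropylsilyloxy)benzyl bromide
Product: 7 (2R)-5-[3-bromo-4-(triisopropylsilyloxy)phenyl]pent-3-yn-2-ol, via alkynylmagnesium alkoxide 6 (not isolated)
Conditions: EtMgBr (2.05 equiv), THF, 0 → 40 °C; CuBr·SMe2 (10 mol %), then 4 (0.9 equiv), THF, 50 °C; aq NH4Cl
Reagents that add atoms: none
Why: Double deprotonation gives the magnesium acetylide/alkoxide, whose alkynyl carbon is benzylated under monovalent copper catalysis (copper-catalysed alkynyl Grignard–benzyl halide coupling) without touching the carbinol stereocentre, the aryl bromide or the silyl ether.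

Step 5
Reactants: 7 (2R)-5-[3-bromo-4-(triisopropylsilyloxy)phenyl]pent-3-yn-2-ol
Product: 8 (2R,3Z)-5-[3-bromo-4-(triisopropylsilyloxy)phenyl]pent-3-en-2-ol
Conditions: H2 (1 atm), Pd/CaCO3 poisoned with Pb(OAc)2, quinoline, EtOAc, rt, stopped after one equivalent of H2
Reagents that add atoms: none
Why: Lindlar semihydrogenation delivers both hydrogens syn on the catalyst surface to give the Z-alkene, and the poisoned catalyst should not cleave the aryl C–Br bond.

Step 6
Reactants: 9 4-hydroxyphenylacetic acid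
Product: 11 2-[4-(triisopropylsilyloxy)phenyl]acetic acid, via silyl ester 10 (not isolated)
Conditions: TIPSCl (2.2 equiv), imidazole (4.5 equiv), DMF, rt; then K2CO3 (1.2 equiv), THF/H2O, rt; acidify to pH 4
Reagents that add atoms: triisopropylsilyl chloride, CC(C)[Si](Cl)(C(C)C)C(C)C
Why: Both acidic OH groups are silylated and the much more labile silyl ester is then hydrolysed selectively by mild aqueous carbonate, leaving the aryl silyl ether.

Step 7
Reactants: 8 (2R,3Z)-5-[3-bromo-4-(triisopropylsilyloxy)phenyl]pent-3-en-2-ol; 11 2-[4-(triisopropylsilyloxy)phenyl]acetic acid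
Product: 12 (2R,3Z)-5-[3-bromo-4-(triisopropylsilyloxy)phenyl]pent-3-en-2-yl 2-[4-(triisopropylsilyloxy)phenyl]acetate
Conditions: DCC (1.1 equiv), DMAP (0.1 equiv), CH2Cl2, 0 °C → rt
Reagents that add atoms: none
Why: Steglich esterification acylates the secondary allylic alcohol at oxygen, so the carbinol C–O bond and its R configuration are retained.

Step 8
Reactants: 12 (2R,3Z)-5-[3-bromo-4-(triisopropylsilyloxy)phenyl]pent-3-en-2-yl 2-[4-(triisopropylsilyloxy)phenyl]acetate
Product: 15 (2S,3R,4E)-3-{[3-bromo-4-(triisopropylsilyloxy)phenyl]methyl}-2-[4-(triisopropylsilyloxy)phenyl]hex-4-enoic acid, via silyl ketene acetal 13 (not isolated), via trimethylsilyl ester 14 (not isolated)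
Conditions: LiN(SiMe3)2 (1.3 equiv), THF, −78 °C; Me3SiCl (1.5 equiv), −78 °C → rt, then 60 °C; 1 M HCl
Reagents that add atoms: none
Why: LiN(SiMe3)2 removes a benzylic α-hydrogen of the arylacetate and Me3SiCl should trap the enolate on oxygen as the (Z)-silyl ketene acetal 13 (aryl cis to OSiMe3), which on warming undergoes the concerted suprafacial [3,3]-sigmatropic Ireland–Claisen shift in which the α-carbon bonds to the alkene carbon carrying the arylmethyl group while the allylic C–O bond breaks. The closest known reaction type is the Ireland–Claisen rearrangement of arylacetates of enantioenriched secondary allylic alcohols with 1,3-chirality transfer; no ring is closed, the six atoms only pass through a chair-like transition state. C2 is set by the ketene acetal geometry (aryl pseudo-equatorial), and C3 by the Z-alkene (arylmethyl pseudo-axial) together with the R carbinol, whose methyl must sit pseudo-equatorial to avoid a 1,3-diaxial clash with that arylmethyl group, so one alkene face is used and the new alkene is E. The step needs a single ketene acetal geometry and chair over boat, which the conjugated aryl enolate and the acyclic Z-allyl unit should secure; the aryl bromide and aryl silyl ethers are inert to the amide base at −78 °C, and the acidic work-up hydrolyses silyl ester 14 to acid 15.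

Step 9
Reactants: 15 (2S,3R,4E)-3-{[3-bromo-4-(triisopropylsilyloxy)phenyl]methyl}-2-[4-(triisopropylsilyloxy)phenyl]hex-4-enoic acid
Product: 16 methyl (2S,3R,4E)-3-{[3-bromo-4-(triisopropylsilyloxy)phenyl]methyl}-2-[4-(triisopropylsilyloxy)phenyl]hex-4-enoate
Conditions: Me3SiCHN2 (2 M in hexanes, 1.5 equiv), toluene/MeOH 4:1, 0 °C → rt
Reagents that add atoms: (trimethylsilyl)diazomethane, C[Si](C)(C)C=[N+]=[N-]
Why: O-methylation of the acid by the diazoalkane is non-basic, so the epimerisable α-aryl centre C2 should not be disturbed.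

Step 10
Reactants: 16 methyl (2S,3R,4E)-3-{[3-bromo-4-(triisopropylsilyloxy)phenyl]methyl}-2-[4-(triisopropylsilyloxy)phenyl]hex-4-enoate
Product: 18 methyl (2S,3S)-4-[3-bromo-4-(triisopropylsilyloxy)phenyl]-3-formyl-2-[4-(triisopropylsilyloxy)phenyl]butanoate, via secondary ozonide 17 (not isolated)
Conditions: O3 (dosed to consumption of 16), CH2Cl2, −78 °C; PPh3 (1.5 equiv), −78 °C → rt; used crude
Reagents that add atoms: ozone, [O-][O+]=O
Why: Ozonolysis with reductive work-up cleaves the only alkene, which is more electron-rich towards ozone than the silylated arenes, and removes the former carbinol carbon as acetaldehyde without breaking any bond at C2 or C3.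

Step 11
Reactants: 18 methyl (2S,3S)-4-[3-bromo-4-(triisopropylsilyloxy)phenyl]-3-formyl-2-[4-(triisopropylsilyloxy)phenyl]butanoate
Product: 19 (2S,3S)-2-{[3-bromo-4-(triisopropylsilyloxy)phenyl]methyl}-4-methoxy-4-oxo-3-[4-(triisopropylsilyloxy)phenyl]butanoic acid
Conditions: NaClO2 (3 equiv), NaH2PO4 (4 equiv), 2-methyl-2-butene (20 equiv), t-BuOH/H2O 4:1, 0 °C → rt
Reagents that add atoms: sodium chlorite, [Na+].[O-]Cl=O
Why: Pinnick oxidation converts the aldehyde into the acid at buffered mild pH without enolising the α-centre, and the alkene scavenger removes hypochlorite before it can chlorinate the arenes.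

Step 12
Reactants: 19 (2S,3S)-2-{[3-bromo-4-(triisopropylsilyloxy)phenyl]methyl}-4-methoxy-4-oxo-3-[4-(triisopropylsilyloxy)phenyl]butanoic acid; 20 prenylboronic acid pinacol ester
Product: 21 (2S,3S)-4-methoxy-2-{[3-(3-methylbut-2-en-1-yl)-4-(triisopropylsilyloxy)phenyl]methyl}-4-oxo-3-[4-(triisopropylsilyloxy)phenyl]butanoic acid
Conditions: Pd(OAc)2 (5 mol %), 2-di-tert-butylphosphino-2′,4′,6′-triisopropylbiphenyl (10 mol %), K3PO4 (aq, 4 equiv), THF, 40 °C; pH 4 work-up
Reagents that add atoms: none
Why: Suzuki–Miyaura coupling of the aryl bromide (as its carboxylate) with the allylboronate, where the bulky di-tert-butylbiarylphosphine on zerovalent palladium should let the σ-allyl intermediate equilibrate to the primary terminus before reductive elimination and so give the linear prenyl arene.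

Step 13
Reactants: 21 (2S,3S)-4-methoxy-2-{[3-(3-methylbut-2-en-1-yl)-4-(triisopropylsilyloxy)phenyl]methyl}-4-oxo-3-[4-(triisopropylsilyloxy)phenyl]butanoic acid
Product: 22 Asperteretal G2, (2S,3S)-2-{[4-hydroxy-3-(3-methylbut-2-en-1-yl)phenyl]methyl}-3-(4-hydroxyphenyl)-4-methoxy-4-oxobutanoic acid
Conditions: Bu4NF (3 equiv), AcOH (3 equiv), THF, 0 °C → rt
Reagents that add atoms: none
Why: Acetic-acid-buffered fluoride cleaves both aryl O–Si bonds while keeping the medium too weakly basic to epimerise the α-aryl ester centre and free of the strong acid that would cyclise the ortho-prenylphenol.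

**Compound list**
1 | 3-bromo-4-hydroxybenzaldehyde | O=Cc1ccc(O)c(Br)c1 | starting material
2 | 3-bromo-4-(triisopropylsilyloxy)benzaldehyde | O=Cc1ccc(O[Si](C(C)C)(C(C)C)C(C)C)c(Br)c1 | intermediate
3 | [3-bromo-4-(triisopropylsilyloxy)phenyl]methanol | OCc1ccc(O[Si](C(C)C)(C(C)C)C(C)C)c(Br)c1 | intermediate
4 | 3-bromo-4-(triisopropylsilyloxy)benzyl bromide | BrCc1ccc(O[Si](C(C)C)(C(C)C)C(C)C)c(Br)c1 | intermediate
5 | (R)-but-3-yn-2-ol | C[C@@H](O)C#C | starting material
6 | bis(bromomagnesium) alkynyl alkoxide of 5 | C[C@@H](O[Mg]Br)C#C[Mg]Br | intermediate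
7 | (2R)-5-[3-bromo-4-(triisopropylsilyloxy)phenyl]pent-3-yn-2-ol | C[C@@H](O)C#CCc1ccc(O[Si](C(C)C)(C(C)C)C(C)C)c(Br)c1 | intermediate
8 | (2R,3Z)-5-[3-bromo-4-(triisopropylsilyloxy)phenyl]pent-3-en-2-ol | C[C@@H](O)/C=C\Cc1ccc(O[Si](C(C)C)(C(C)C)C(C)C)c(Br)c1 | intermediate
9 | 4-hydroxyphenylacetic acid | O=C(O)Cc1ccc(O)cc1 | starting material
10 | triisopropylsilyl 2-[4-(triisopropylsilyloxy)phenyl]acetate | CC(C)[Si](OC(=O)Cc1ccc(O[Si](C(C)C)(C(C)C)C(C)C)cc1)(C(C)C)C(C)C | intermediate
11 | 2-[4-(triisopropylsilyloxy)phenyl]acetic acid | O=C(O)Cc1ccc(O[Si](C(C)C)(C(C)C)C(C)C)cc1 | intermediate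
12 | (2R,3Z)-5-[3-bromo-4-(triisopropylsilyloxy)phenyl]pent-3-en-2-yl 2-[4-(triisopropylsilyloxy)phenyl]acetate | C[C@@H](OC(=O)Cc1ccc(O[Si](C(C)C)(C(C)C)C(C)C)cc1)/C=C\Cc1ccc(O[Si](C(C)C)(C(C)C)C(C)C)c(Br)c1 | intermediate
13 | (Z)-trimethylsilyl ketene acetal of 12 (aryl cis to OSiMe3) | C[Si](C)(C)O/C(O[C@H](C)/C=C\Cc1ccc(O[Si](C(C)C)(C(C)C)C(C)C)c(Br)c1)=C\c1ccc(O[Si](C(C)C)(C(C)C)C(C)C)cc1 | intermediate
14 | trimethylsilyl (2S,3R,4E)-3-{[3-bromo-4-(triisopropylsilyloxy)phenyl]methyl}-2-[4-(triisopropylsilyloxy)phenyl]hex-4-enoate | C[Si](C)(C)OC(=O)[C@H](c1ccc(O[Si](C(C)C)(C(C)C)C(C)C)cc1)[C@H](Cc1ccc(O[Si](C(C)C)(C(C)C)C(C)C)c(Br)c1)/C=C/C | intermediate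
15 | (2S,3R,4E)-3-{[3-bromo-4-(triisopropylsilyloxy)phenyl]methyl}-2-[4-(triisopropylsilyloxy)phenyl]hex-4-enoic acid | OC(=O)[C@H](c1ccc(O[Si](C(C)C)(C(C)C)C(C)C)cc1)[C@H](Cc1ccc(O[Si](C(C)C)(C(C)C)C(C)C)c(Br)c1)/C=C/C | intermediate
16 | methyl (2S,3R,4E)-3-{[3-bromo-4-(triisopropylsilyloxy)phenyl]methyl}-2-[4-(triisopropylsilyloxy)phenyl]hex-4-enoate | COC(=O)[C@H](c1ccc(O[Si](C(C)C)(C(C)C)C(C)C)cc1)[C@H](Cc1ccc(O[Si](C(C)C)(C(C)C)C(C)C)c(Br)c1)/C=C/C | intermediate
17 | secondary ozonide of 16 (3-methyl-1,2,4-trioxolan-5-yl compound, mixture of ring stereoisomers) | COC(=O)[C@H](c1ccc(O[Si](C(C)C)(C(C)C)C(C)C)cc1)[C@H](Cc1ccc(O[Si](C(C)C)(C(C)C)C(C)C)c(Br)c1)C1OC(C)OO1 | intermediate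
18 | methyl (2S,3S)-4-[3-bromo-4-(triisopropylsilyloxy)phenyl]-3-formyl-2-[4-(triisopropylsilyloxy)phenyl]butanoate | COC(=O)[C@H](c1ccc(O[Si](C(C)C)(C(C)C)C(C)C)cc1)[C@H](Cc1ccc(O[Si](C(C)C)(C(C)C)C(C)C)c(Br)c1)C=O | intermediate
19 | (2S,3S)-2-{[3-bromo-4-(triisopropylsilyloxy)phenyl]methyl}-4-methoxy-4-oxo-3-[4-(triisopropylsilyloxy)phenyl]butanoic acid | COC(=O)[C@H](c1ccc(O[Si](C(C)C)(C(C)C)C(C)C)cc1)[C@H](Cc1ccc(O[Si](C(C)C)(C(C)C)C(C)C)c(Br)c1)C(=O)O | intermediate
20 | prenylboronic acid pinacol ester | CC(C)=CCB1OC(C)(C)C(C)(C)O1 | starting material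
21 | (2S,3S)-4-methoxy-2-{[3-(3-methylbut-2-en-1-yl)-4-(triisopropylsilyloxy)phenyl]methyl}-4-oxo-3-[4-(triisopropylsilyloxy)phenyl]butanoic acid | COC(=O)[C@H](c1ccc(O[Si](C(C)C)(C(C)C)C(C)C)cc1)[C@H](Cc1ccc(O[Si](C(C)C)(C(C)C)C(C)C)c(CC=C(C)C)c1)C(=O)O | intermediate
22 | Asperteretal G2 | COC(=O)[C@H](c1ccc(O)cc1)[C@H](Cc1ccc(O)c(CC=C(C)C)c1)C(=O)O | target

**Totals**
Total step count: 13. Longest linear sequence: 12 steps (from 1 through steps 1–5 and 7–13; step 6 is a one-step branch).

**Steps most likely to fail**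

Step 8. The process at risk is enolisation to the wrong or a mixed ketene acetal geometry (aryl trans to the O-silyl oxygen), which would invert C2 relative to C3, together with leakage through a boat transition state. The fallback changes the stereochemical pairing of the substrate and not only the base. It sets out from 4: (S)-but-3-yn-2-ol F1 is doubly deprotonated with EtMgBr to its bis(bromomagnesium) alkynyl alkoxide F2 and benzylated with 4 under CuBr·SMe2 catalysis to (2S)-5-[3-bromo-4-(triisopropylsilyloxy)phenyl]pent-3-yn-2-ol F3. Hydroxyl-directed trans-hydroalumination with NaAlH2(OCH2CH2OCH3)2 in THF at 0 °C and protonolysis should give (2S,3E)-5-[3-bromo-4-(triisopropylsilyloxy)phenyl]pent-3-en-2-ol F4, which is esterified with 11 (DCC, DMAP) to the (2S,3E)-allylic arylacetate F5. Enolisation and silylation under the conditions that favour the opposite geometry then pass through the (E)-trimethylsilyl ketene acetal F6 (aryl trans to OSiMe3, pseudo-axial in the chair, with arylmethyl and methyl both pseudo-equatorial). This should rearrange to the same silyl ester 14, and acidic work-up brings the route back at acid 15.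

Step 12. The processes at risk are γ-coupling to the branched reverse-prenyl isomer, slow oxidative addition beside the bulky silyloxy group, and base-mediated epimerisation of the α-aryl ester centre in warm aqueous phosphate. The fallback removes the regiochemical question by coupling a symmetrical allyl unit under anhydrous fluoride activation. It sets out from 19: allylboronic acid pinacol ester, Pd(PPh3)4 and CsF in THF at 65 °C should give (2S,3S)-4-methoxy-4-oxo-2-{[3-(prop-2-en-1-yl)-4-(triisopropylsilyloxy)phenyl]methyl}-3-[4-(triisopropylsilyloxy)phenyl]butanoic acid F7. Cross-metathesis of F7 with excess 2-methyl-2-butene and the second-generation Grubbs catalyst (H2IMes)(PCy3)Cl2Ru=CHPh in CH2Cl2 at 40 °C then installs the trisubstituted alkene and returns to the route at 21.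

Step 10. The processes at risk are over-oxidation of the electron-rich silyloxyarene rings once the alkene is consumed and epimerisation of the α-branched aldehyde during peroxide reduction. The fallback replaces ozone by osmium-based cleavage and sets out from 16: one-pot OsO4 (cat.), NaIO4 and 2,6-lutidine in dioxane/H2O at rt dihydroxylates the propenyl group to the transient methyl (2S,3S)-3-{[3-bromo-4-(triisopropylsilyloxy)phenyl]methyl}-4,5-dihydroxy-2-[4-(triisopropylsilyloxy)phenyl]hexanoate F8. Periodate cleaves F8 in the same flask before it can lactonise onto the methyl ester, and the route is rejoined at aldehyde 18.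

**Further compounds**
F1 | step 8 | (S)-but-3-yn-2-ol | C[C@H](O)C#C
F2 | step 8 | bis(bromomagnesium) alkynyl alkoxide of (S)-but-3-yn-2-ol | C[C@H](O[Mg]Br)C#C[Mg]Br
F3 | step 8 | (2S)-5-[3-bromo-4-(triisopropylsilyloxy)phenyl]pent-3-yn-2-ol | C[C@H](O)C#CCc1ccc(O[Si](C(C)C)(C(C)C)C(C)C)c(Br)c1
F4 | step 8 | (2S,3E)-5-[3-bromo-4-(triisopropylsilyloxy)phenyl]pent-3-en-2-ol | C[C@H](O)/C=C/Cc1ccc(O[Si](C(C)C)(C(C)C)C(C)C)c(Br)c1
F5 | step 8 | (2S,3E)-5-[3-bromo-4-(triisopropylsilyloxy)phenyl]pent-3-en-2-yl 2-[4-(triisopropylsilyloxy)phenyl]acetate | C[C@H](OC(=O)Cc1ccc(O[Si](C(C)C)(C(C)C)C(C)C)cc1)/C=C/Cc1ccc(O[Si](C(C)C)(C(C)C)C(C)C)c(Br)c1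
F6 | step 8 | (E)-trimethylsilyl ketene acetal of F5 (aryl trans to OSiMe3) | C[Si](C)(C)O/C(O[C@@H](C)/C=C/Cc1ccc(O[Si](C(C)C)(C(C)C)C(C)C)c(Br)c1)=C/c1ccc(O[Si](C(C)C)(C(C)C)C(C)C)cc1
F7 | step 12 | (2S,3S)-4-methoxy-4-oxo-2-{[3-(prop-2-en-1-yl)-4-(triisopropylsilyloxy)phenyl]methyl}-3-[4-(triisopropylsilyloxy)phenyl]butanoic acid | COC(=O)[C@H](c1ccc(O[Si](C(C)C)(C(C)C)C(C)C)cc1)[C@H](Cc1ccc(O[Si](C(C)C)(C(C)C)C(C)C)c(CC=C)c1)C(=O)O
F8 | step 10 | methyl (2S,3S)-3-{[3-bromo-4-(triisopropylsilyloxy)phenyl]methyl}-4,5-dihydroxy-2-[4-(triisopropylsilyloxy)phenyl]hexanoate (mixture at the two carbinol carbons) | COC(=O)[C@H](c1ccc(O[Si](C(C)C)(C(C)C)C(C)C)cc1)[C@H](Cc1ccc(O[Si](C(C)C)(C(C)C)C(C)C)c(Br)c1)C(O)C(C)O
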